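**Plan**

1. Retrosynthesis: the two O–CH3 bonds are cut first (phenol protection). The C11′–C12′ bond in the middle of the tricosyl chain follows, as an alkyl–alkyl cross-coupling of a primary bromide with a primary alkylborane made in the flask from dodec-1-ene. The pyranone ring is then cut at O1–C2 and C2–C3, and last the two aryl–CH3 bonds at C6 and C8.
2. Forward: the benzene ring is bought as phloroacetophenone and C-methylated at both free positions. The pyranone ring is then closed with a 12-carbon ω-bromo acid, which leaves an 11-bromoundecyl arm on C2. The C12 half of the chain is joined last, before demethylation.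
3. Enabling feature: the C2 substituent is an unbranched (CH2)22CH3 chain without heteroatoms, so C11′ and C12′ are both unhindered CH2 carbons, ten methylenes away from the pyranone ring. The benzo ring (C4a, C5–C8, C8a) is fully substituted and the 2,4,6-trioxygenated acetophenone core is mirror-symmetric. The bromide is therefore the only reactive C–X site, and neither C-methylation nor ring closure has a regiochemical alternative.
4. Stereochemistry: the target has no stereocentre and no stereogenic double bond, so nothing needs to be controlled.

Key step: step 5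

Remark: side-chain carbons are numbered C1′ (bonded to chromone C2) to C23′; phloroacetophenone is used in anhydrous form.

**Route**

Step 1
Reactants: 1 1-(2,4,6-trihydroxyphenyl)ethanone (phloroacetophenone)
Product: 2 1-(2,4,6-trihydroxy-3,5-dimethylphenyl)ethanone
Conditions: MeI (2.2 equiv), NaOMe (3 equiv), MeOH, 0 °C → rt
Reagents that add atoms: iodomethane, CI
Why: C-alkylation of a phloroglucinol phenoxide: in methanol the phenoxide oxygens are hydrogen-bonded, so MeI should attack the two equivalent free ring carbons C3 and C5, and each dienone re-aromatises by tautomerisation; two equivalents of MeI limit further methylation to gem-dimethyl dienones.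

Step 2
Reactants: 2 1-(2,4,6-trihydroxy-3,5-dimethylphenyl)ethanone
Product: 3 1-(2-hydroxy-4,6-dimethoxy-3,5-dimethylphenyl)ethanone
Conditions: Me2SO4 (2.1 equiv), K2CO3, acetone, reflux
Reagents that add atoms: dimethyl sulfate, COS(=O)(=O)OC
Why: Williamson ether synthesis with a hard electrophile in an aprotic solvent goes to oxygen; the 4-OH and one of the two equivalent 2/6-OH groups should be methylated, while the last OH is tied to the acetyl carbonyl by a strong hydrogen bond and stays free at two equivalents of reagent.

Step 3
Reactants: 3 1-(2-hydroxy-4,6-dimethoxy-3,5-dimethylphenyl)ethanone; 4 12-bromododecanoic acid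
Product: 6 2-acetyl-3,5-dimethoxy-4,6-dimethylphenyl 12-bromododecanoate, via 12-bromododecanoyl chloride 5 (not isolated)
Conditions: 4, (COCl)2 (1.2 equiv), DMF (cat.), CH2Cl2, 0 °C → rt, evaporate; then 3, Et3N, DMAP (cat.), CH2Cl2, 0 °C → rt
Reagents that add atoms: none
Why: acid chloride formation followed by DMAP-catalysed O-acylation of the hindered, chelated phenol; nothing in these conditions displaces the primary bromide.

Step 4
Reactants: 6 2-acetyl-3,5-dimethoxy-4,6-dimethylphenyl 12-bromododecanoate
Product: 8 2-(11-bromoundecyl)-5,7-dimethoxy-6,8-dimethyl-4H-chromen-4-one, via the bromo 1,3-diketone 7 (not isolated)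
Conditions: LiHMDS (3 equiv), THF, −78 → 0 °C; 1 M HCl work-up; then AcOH, H2SO4 (cat.), 90 °C
Reagents that add atoms: none
Why: Baker–Venkataraman rearrangement: the lithium enolate of the aryl methyl ketone attacks the neighbouring ester carbonyl through a six-membered transition state (intramolecular Claisen condensation, O→C acyl shift) to form the C2–C3 bond, and acid then closes the pyranone by 6-exo-trig attack of the freed phenol oxygen on the chain carbonyl with loss of water; low temperature in THF should keep the lithium enolate from alkylating the primary bromide.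

Step 5
Reactants: 8 2-(11-bromoundecyl)-5,7-dimethoxy-6,8-dimethyl-4H-chromen-4-one; 9 dodec-1-ene
Product: 11 5,7-dimethoxy-6,8-dimethyl-2-tricosyl-4H-chromen-4-one, via B-dodecyl-9-BBN 10 (not isolated)
Conditions: 9 (1.4 equiv), 9-BBN dimer (0.65 equiv), THF, rt; then 8, Pd(OAc)2 (4 mol %), PCy3 (8 mol %), K3PO4·H2O (1.3 equiv), THF, rt; no oxidative work-up
Reagents that add atoms: none
Why: 9-BBN adds syn and anti-Markovnikov across dodec-1-ene to place boron on C1 (the future C12′); Pd(0)/PCy3 then inserts by SN2-type oxidative addition into the primary C–Br bond of 8 (the future C11′), hydroxide from K3PO4·H2O turns 10 into a borate that transfers only its primary dodecyl group to palladium, and reductive elimination forms the C11′–C12′ bond. The closest known reaction type is the room-temperature alkyl–alkyl Suzuki–Miyaura coupling of primary alkyl bromides bearing β-hydrogens with B-alkyl-9-BBN reagents. No ring is closed and no stereocentre is formed. The step needs cross- over homo-coupling and reductive elimination over β-hydride elimination: the first is inherent in the nucleophile/electrophile pairing, the second should be secured by the bulky, electron-rich PCy3 and by both reacting carbons being unbranched CH2 groups. Chemoselectivity rests on the substrate: the bromide is the only C–X bond, the benzo ring (C5–C8) is fully substituted, the phenols are methyl ethers so no phenoxide can be alkylated by the bromide, and the C4 vinylogous-ester carbonyl should not be reduced because the alkene is used in slight excess over B–H.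

Step 6
Reactants: 11 5,7-dimethoxy-6,8-dimethyl-2-tricosyl-4H-chromen-4-one
Product: 12 5,7-dihydroxy-6,8-dimethyl-2-tricosyl-4H-chromen-4-one (target)
Conditions: BBr3 (5 equiv), CH2Cl2, −78 °C → rt; then ice-water
Reagents that add atoms: none
Why: Lewis acid ether cleavage: BBr3 binds each methoxy oxygen and bromide removes the methyl group by SN2; the C5 ether is activated by chelation of boron between O5 and the C4 carbonyl, the C7 ether is twisted out of conjugation by the C6 and C8 methyl groups and should complex readily, and the pyranone and the saturated chain are inert to the reagent.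

**Compound list**

1 | 1-(2,4,6-trihydroxyphenyl)ethanone (phloroacetophenone) | CC(=O)c1c(O)cc(O)cc1O | starting material
2 | 1-(2,4,6-trihydroxy-3,5-dimethylphenyl)ethanone | CC(=O)c1c(O)c(C)c(O)c(C)c1O | intermediate
3 | 1-(2-hydroxy-4,6-dimethoxy-3,5-dimethylphenyl)ethanone | CC(=O)c1c(O)c(C)c(OC)c(C)c1OC | intermediate
4 | 12-bromododecanoic acid | OC(=O)CCCCCCCCCCCBr | starting material
5 | 12-bromododecanoyl chloride | ClC(=O)CCCCCCCCCCCBr | intermediate
6 | 2-acetyl-3,5-dimethoxy-4,6-dimethylphenyl 12-bromododecanoate | CC(=O)c1c(OC(=O)CCCCCCCCCCCBr)c(C)c(OC)c(C)c1OC | intermediate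
7 | 14-bromo-1-(2-hydroxy-4,6-dimethoxy-3,5-dimethylphenyl)tetradecane-1,3-dione | O=C(CC(=O)CCCCCCCCCCCBr)c1c(O)c(C)c(OC)c(C)c1OC | intermediate
8 | 2-(11-bromoundecyl)-5,7-dimethoxy-6,8-dimethyl-4H-chromen-4-one | BrCCCCCCCCCCCc1cc(=O)c2c(OC)c(C)c(OC)c(C)c2o1 | intermediate
9 | dodec-1-ene | C=CCCCCCCCCCC | starting material
10 | 9-dodecyl-9-borabicyclo[3.3.1]nonane (B-dodecyl-9-BBN) | CCCCCCCCCCCCB1C2CCCC1CCC2 | intermediate
11 | 5,7-dimethoxy-6,8-dimethyl-2-tricosyl-4H-chromen-4-one | CCCCCCCCCCCCCCCCCCCCCCCc1cc(=O)c2c(OC)c(C)c(OC)c(C)c2o1 | intermediate
12 | 5,7-dihydroxy-6,8-dimethyl-2-tricosyl-4H-chromen-4-one | CCCCCCCCCCCCCCCCCCCCCCCc1cc(=O)c2c(O)c(C)c(O)c(C)c2o1 | target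

**Summary**

Total step count: 6. Longest linear sequence: 6 steps (1 → 2 → 3 → 6 → 8 → 11 → 12); compounds 4 and 9 are bought and enter directly.

Steps most likely to fail:

Step 5 (key step). The alkylpalladium intermediate may undergo β-hydride elimination before transmetalation, oxidative addition of the unactivated bromide may be slow, or residual B–H may reduce the C4 carbonyl. The fallback makes the same C11′–C12′ link as a double bond and then saturates it. It sets out from 8: Kornblum oxidation (DMSO, NaHCO3, 110 °C) should give 11-(5,7-dimethoxy-6,8-dimethyl-4-oxo-4H-chromen-2-yl)undecanal F1. The ylide from dodecyltriphenylphosphonium bromide is pre-formed (NaHMDS, THF) and F1 is added to it at −78 °C in a Wittig olefination, which should give 5,7-dimethoxy-6,8-dimethyl-2-[(11Z)-tricos-11-en-1-yl]-4H-chromen-4-one F2. Hydrogenation of the isolated alkene (H2, 1 atm, Pd/C, EtOAc, stopped after one equivalent) comes back to the route at 11.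

Step 4. The lithium enolate or phenoxide may be alkylated by the primary bromide, or the aryl ester enolate may fragment to a ketene, in competition with the acyl shift. The fallback builds the pyranone before the bromide is introduced. It sets out from 3: Claisen condensation with ethyl acetate (NaH, EtOAc, reflux) should give 1-(2-hydroxy-4,6-dimethoxy-3,5-dimethylphenyl)butane-1,3-dione F3. Acid cyclodehydration (AcOH, cat. H2SO4) should give 5,7-dimethoxy-2,6,8-trimethyl-4H-chromen-4-one F4. Deprotonation of the 2-methyl group to the vinylogous enolate (LDA, THF, −78 °C) and alkylation with excess 1,10-dibromodecane comes back to the route at 8.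

Step 1. Over-alkylation to gem-dimethyl cyclohexadienones, incomplete methylation and competing O-methylation may give a mixture that is hard to separate. The fallback installs the two carbons by aminomethylation and then reduces them. It sets out from 1: double Mannich reaction (aqueous formaldehyde, morpholine, EtOH) at the only two free ring positions should give 1-[2,4,6-trihydroxy-3,5-bis(morpholin-4-ylmethyl)phenyl]ethanone F5. Hydrogenolysis of the two benzylic C–N bonds (H2, Pd/C, AcOH–MeOH, 50 °C) comes back to the route at 2.

**Further compounds**

F1 | step 5 | 11-(5,7-dimethoxy-6,8-dimethyl-4-oxo-4H-chromen-2-yl)undecanal | O=CCCCCCCCCCCc1cc(=O)c2c(OC)c(C)c(OC)c(C)c2o1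
F2 | step 5 | 5,7-dimethoxy-6,8-dimethyl-2-[(11Z)-tricos-11-en-1-yl]-4H-chromen-4-one | CCCCCCCCCCC/C=C\CCCCCCCCCCc1cc(=O)c2c(OC)c(C)c(OC)c(C)c2o1
F3 | step 4 | 1-(2-hydroxy-4,6-dimethoxy-3,5-dimethylphenyl)butane-1,3-dione | CC(=O)CC(=O)c1c(O)c(C)c(OC)c(C)c1OC
F4 | step 4 | 5,7-dimethoxy-2,6,8-trimethyl-4H-chromen-4-one | Cc1cc(=O)c2c(OC)c(C)c(OC)c(C)c2o1
F5 | step 1 | 1-[2,4,6-trihydroxy-3,5-bis(morpholin-4-ylmethyl)phenyl]ethanone | CC(=O)c1c(O)c(CN2CCOCC2)c(O)c(CN2CCOCC2)c1O
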